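## Retrosynthetic overview

1. Target ⇐ methyl ent‑halimate (22) by Sharpless epoxidation, Payne rearrangement/hydrolysis and acetylation (sets C13, C14).
2. Halimane core 21 ⇐ ent‑labd‑8‑ene diester 19 by an acid‑triggered 1,2‑methyl shift C10→C9, relayed by the C18 ester (sets C8, C9 and the 1(10)‑alkene).
3. 19 ⇐ bicyclic enol triflate 14 + vinyl‑BF3K (C11–C12) + methyl but‑2‑ynoate (C13–C16).
4. 14 ⇐ ring‑B ketone 8 by C8 methylation, triflation and intramolecular ester‑enolate alkylation that closes ring A (sets C4).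
5. 8 ⇐ 2‑methylcyclohexenone (ring B) + methyl propanoate + 1‑chloro‑3‑iodopropane by asymmetric Mukaiyama–Michael addition/alkylation (sets C5, C10). Ring order: B, then A.

Note: C1–C20 refer to labdane/halimane numbering.
The enantiomer of the oxazaborolidinium catalyst that gives the (R)‑configured Michael adduct is chosen by trial.

## Route

Step 1
Reactants: 1 methyl propanoate
Product: 3 1-methoxy-1-(trimethylsilyloxy)prop-1-ene (E/Z mixture), via lithium enolate 2 (not isolated)
Conditions: LDA, THF, −78 °C; TMSCl, −78 → 23 °C; distil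
Reagents that add atoms: chlorotrimethylsilane, C[Si](C)(C)Cl
Why: Kinetic ester enolisation and O‑silylation give the silyl ketene acetal needed for a Lewis‑acid Mukaiyama–Michael addition (no stereocentre).

Step 2
Reactants: 3 silyl ketene acetal; 4 2-methylcyclohex-2-en-1-one; 5 1-chloro-3-iodopropane
Product: 8 methyl 2-[(1R,2R)-2-(3-chloropropyl)-2-methyl-3-oxocyclohexyl]propanoate (propanoate C-2 epimers), via silyl enol ether 6 (not isolated), via ammonium enolate 7 (not isolated)
Conditions: o-tolyl-CBS-oxazaborolidine·HNTf2 (10 mol %, whichever enantiomer leads to the 1R adduct 6), Ph3PO (25 mol %), toluene, −20 °C; then THF, BnMe3N+F− (anhydrous), 5, −78 → 0 °C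
Reagents that add atoms: none
Why: Catalytic asymmetric Mukaiyama–Michael addition sets C5 (the cationic chiral Lewis acid shields one face of the enone β‑carbon) and gives a regiodefined silyl enol ether; the fluoride‑released enolate is then C‑alkylated by the iodide end of 5 anti to the C5 substituent, setting quaternary C10 trans, while the propanoate α‑centre is erased in step 5.

Step 3
Reactants: 8 keto ester
Product: 10 methyl 2-[(1R,2R)-2-(3-chloropropyl)-2,4-dimethyl-3-oxocyclohexyl]propanoate (epimers at ring C-4 and propanoate C-2), via lithium enolate 9 (not isolated)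
Conditions: LDA (1.05 equiv), THF, −78 °C; MeI, −78 → −20 °C
Reagents that add atoms: iodomethane, CI
Why: Kinetic enolate alkylation at the only enolisable ketone α‑carbon (C8) installs C17; the ketone is deprotonated before the less acidic ester, and the C8 configuration is irrelevant because C8 becomes sp2 in step 4.

Step 4
Reactants: 10 methyl ketone
Product: 12 methyl 2-[(1R,2R)-2-(3-chloropropyl)-2,4-dimethyl-3-(trifluoromethylsulfonyloxy)cyclohex-3-en-1-yl]propanoate, via potassium enolate 11 (not isolated)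
Conditions: KHMDS, THF, −78 °C; PhNTf2, −78 → 0 °C
Reagents that add atoms: N-phenylbis(trifluoromethanesulfonimide), O=S(=O)(N(c1ccccc1)S(=O)(=O)C(F)(F)F)C(F)(F)F
Why: Enol triflate formation can only go toward C8 (C10 is quaternary), giving the tetrasubstituted C8=C9 triflate, which also masks the ketone for the next enolate step.

Step 5
Reactants: 12 enol triflate
Product: 14 methyl (1S,4aR,8aS)-1,4a,6-trimethyl-5-(trifluoromethylsulfonyloxy)-1,2,3,4,4a,7,8,8a-octahydronaphthalene-1-carboxylate, via lithium ester enolate 13 (not isolated)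
Conditions: LDA, THF/DMPU, −78 → 23 °C
Reagents that add atoms: none
Why: Intramolecular 6‑exo‑tet enolate alkylation closes ring A as a trans‑decalin; the tether delivers C3 to the enolate face syn to C10, and A(1,3) strain holds H5 in the enolate plane, so the ester ends equatorial (cis to H5) and the methyl axial, giving C4 = S.

Step 6
Reactants: 14 bicyclic triflate; 15 potassium vinyltrifluoroborate
Product: 16 methyl (1S,4aR,8aS)-5-ethenyl-1,4a,6-trimethyl-1,2,3,4,4a,7,8,8a-octahydronaphthalene-1-carboxylate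
Conditions: PdCl2(dppf)·CH2Cl2 (5 mol %), Et3N, n-PrOH, 90 °C
Reagents that add atoms: none
Why: Suzuki–Miyaura coupling of an alkenyl triflate with the small vinyl nucleophile tolerates the hindered C9 position and the ester (no stereocentre formed).

Step 7
Reactants: 16 diene; 17 methyl but-2-ynoate
Product: 19 methyl (1S,4aR,8aS)-5-[(3E)-5-methoxy-3-methyl-5-oxopent-3-en-1-yl]-1,4a,6-trimethyl-1,2,3,4,4a,7,8,8a-octahydronaphthalene-1-carboxylate (dimethyl ent-labda-8,13E-diene-15,18-dioate), via alkylborane 18 (not isolated)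
Conditions: 9-BBN-H, THF, 0 → 23 °C; then 17, CuOAc (10 mol %), P(OPh)3, t-BuOK (10 mol %), t-BuOH, dioxane, 40 °C
Reagents that add atoms: none
Why: 9‑BBN hydroborates only the terminal vinyl group (anti‑Markovnikov), and copper‑catalysed conjugate addition of the alkylborane to the ynoate with syn protonation gives the 13E enoate, which is inert to the acid used next.

Step 8
Reactants: 19 ent-labd-8-ene diester
Product: 21 methyl (1S,5S,6R,8aS)-5-[(3E)-5-methoxy-3-methyl-5-oxopent-3-en-1-yl]-1,5,6-trimethyl-1,2,3,5,6,7,8,8a-octahydronaphthalene-1-carboxylate (dimethyl ent-halima-1(10),13E-diene-15,18-dioate), via dioxolenium triflate 20 (not isolated)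
Conditions: TfOH (3 equiv), CH2Cl2/HFIP, −78 → −40 °C; then 2,6-di-tert-butyl-4-methylpyridine (5 equiv), −40 → 0 °C
Reagents that add atoms: none
Why: Proposed new method: protonation of C8=C9 on the β face (anti to the axial C10 methyl) gives the C9 cation, the C10 methyl migrates antiperiplanar to C9 (Wagner–Meerwein 1,2‑shift, setting C8 and C9), and the C10 cation is caught by the cis C4 ester carbonyl as a bridged dialkoxycarbenium ion that holds H5 in place; the hindered, non‑nucleophilic base then effects anti‑E2 in which only H1α is antiperiplanar to C10–O, giving the 1(10)‑alkene and restoring the ester; closest known reactions are BF3‑mediated 1,2‑H/1,2‑Me shifts of drim‑8‑enes (which end at the 5(10)‑alkene) and neighbouring‑ester (acyloxonium) participation.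

Step 9
Reactants: 21 halimadiene diester
Product: 22 methyl (1S,5S,6R,8aS)-5-[(3E)-5-hydroxy-3-methylpent-3-en-1-yl]-1,5,6-trimethyl-1,2,3,5,6,7,8,8a-octahydronaphthalene-1-carboxylate (methyl ent-halimate)
Conditions: DIBAL-H (2.2 equiv), CH2Cl2, −78 °C; Rochelle salt
Reagents that add atoms: none
Why: Chemoselective 1,2‑reduction of the unhindered enoate to the E‑allylic alcohol; the neopentylic tertiary C18 ester is far slower at −78 °C.

Step 10
Reactants: 22 allylic alcohol
Product: 23 methyl (1S,5S,6R,8aS)-5-{2-[(2R,3R)-3-(hydroxymethyl)-2-methyloxiran-2-yl]ethyl}-1,5,6-trimethyl-1,2,3,5,6,7,8,8a-octahydronaphthalene-1-carboxylate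
Conditions: Ti(OiPr)4 (10 mol %), D-(−)-DET (12 mol %), TBHP, 4 Å MS, CH2Cl2, −20 °C
Reagents that add atoms: tert-butyl hydroperoxide, CC(C)(C)OO
Why: Sharpless asymmetric epoxidation of a geraniol‑type E‑allylic alcohol is reagent‑controlled (D‑tartrate gives the 13R,14R epoxide) and leaves the non‑allylic 1(10)‑alkene untouched.

Step 11
Reactants: 23 epoxy alcohol
Product: 26 (1S,5S,6R,8aS)-5-[(3R,4S)-3,4,5-trihydroxy-3-methylpentyl]-1,5,6-trimethyl-1,2,3,5,6,7,8,8a-octahydronaphthalene-1-carboxylic acid, via epoxy alkoxide 24 (not isolated), via triol ester 25 (not isolated)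
Conditions: KOH (excess), DMSO/H2O 5:1, 90 °C; then 1 M HCl to pH 4, 0 °C
Reagents that add atoms: potassium hydroxide, [K+].[OH-]
Why: Payne rearrangement (the C15 alkoxide displaces the epoxide at C14 with inversion, C13 retained) exposes a terminal epoxide that hydroxide opens at C15 to give the 13R,14S triol, and the hot hydroxide also saponifies the hindered methyl ester; mild cold acidification avoids lactonisation onto the 1(10)‑alkene.

Step 12
Reactants: 26 triol acid
Product: 27 (1S,5S,6R,8aS)-5-[(3R,4S)-4,5-diacetoxy-3-hydroxy-3-methylpentyl]-1,5,6-trimethyl-1,2,3,5,6,7,8,8a-octahydronaphthalene-1-carboxylic acid (CNP0224606.1)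
Conditions: Ac2O, pyridine, 0 → 23 °C; aqueous work-up
Reagents that add atoms: acetic anhydride, CC(=O)OC(C)=O
Why: Acetylation esterifies the primary and secondary hydroxyls only; the tertiary C13–OH does not react without DMAP or heat, and the mixed anhydride of the acid is hydrolysed on work‑up.

## Compound list

1 | methyl propanoate | CCC(=O)OC | starting material
2 | lithium 1-methoxyprop-1-en-1-olate | CC=C(OC)O[Li] | intermediate (not isolated)
3 | 1-methoxy-1-(trimethylsilyloxy)prop-1-ene (E/Z) | CC=C(OC)O[Si](C)(C)C | intermediate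
4 | 2-methylcyclohex-2-en-1-one | CC1=CCCCC1=O | starting material
5 | 1-chloro-3-iodopropane | ClCCCI | starting material
6 | methyl 2-[(1R)-2-methyl-3-(trimethylsilyloxy)cyclohex-2-en-1-yl]propanoate (propanoate C-2 epimers) | C[Si](C)(C)OC1=C(C)[C@H](CCC1)C(C)C(=O)OC | intermediate (not isolated)
7 | benzyltrimethylammonium (3R)-3-(1-methoxy-1-oxopropan-2-yl)-2-methylcyclohex-1-en-1-olate | C[N+](C)(C)Cc1ccccc1.[O-]C1=C(C)[C@H](CCC1)C(C)C(=O)OC | intermediate (not isolated)
8 | methyl 2-[(1R,2R)-2-(3-chloropropyl)-2-methyl-3-oxocyclohexyl]propanoate (propanoate C-2 epimers) | O=C1CCC[C@H](C(C)C(=O)OC)[C@@]1(C)CCCCl | intermediate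
9 | lithium (5R,6R)-6-(3-chloropropyl)-5-(1-methoxy-1-oxopropan-2-yl)-6-methylcyclohex-1-en-1-olate | [Li]OC1=CCC[C@H](C(C)C(=O)OC)[C@@]1(C)CCCCl | intermediate (not isolated)
10 | methyl 2-[(1R,2R)-2-(3-chloropropyl)-2,4-dimethyl-3-oxocyclohexyl]propanoate (epimers at ring C-4 and propanoate C-2) | O=C1C(C)CC[C@H](C(C)C(=O)OC)[C@@]1(C)CCCCl | intermediate
11 | potassium (5R,6R)-6-(3-chloropropyl)-5-(1-methoxy-1-oxopropan-2-yl)-2,6-dimethylcyclohex-1-en-1-olate | [K]OC1=C(C)CC[C@H](C(C)C(=O)OC)[C@@]1(C)CCCCl | intermediate (not isolated)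
12 | methyl 2-[(1R,2R)-2-(3-chloropropyl)-2,4-dimethyl-3-(trifluoromethylsulfonyloxy)cyclohex-3-en-1-yl]propanoate | O=S(=O)(OC1=C(C)CC[C@H](C(C)C(=O)OC)[C@@]1(C)CCCCl)C(F)(F)F | intermediate
13 | lithium 1-methoxy-2-[(1S,2R)-2-(3-chloropropyl)-2,4-dimethyl-3-(trifluoromethylsulfonyloxy)cyclohex-3-en-1-yl]prop-1-en-1-olate | O=S(=O)(OC1=C(C)CC[C@H](C(C)=C(OC)O[Li])[C@@]1(C)CCCCl)C(F)(F)F | intermediate (not isolated)
14 | methyl (1S,4aR,8aS)-1,4a,6-trimethyl-5-(trifluoromethylsulfonyloxy)-1,2,3,4,4a,7,8,8a-octahydronaphthalene-1-carboxylate | O=S(=O)(OC1=C(C)CC[C@H]2[C@@]1(C)CCC[C@]2(C)C(=O)OC)C(F)(F)F | intermediate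
15 | potassium vinyltrifluoroborate | C=C[B-](F)(F)F.[K+] | starting material
16 | methyl (1S,4aR,8aS)-5-ethenyl-1,4a,6-trimethyl-1,2,3,4,4a,7,8,8a-octahydronaphthalene-1-carboxylate | C=CC1=C(C)CC[C@H]2[C@@]1(C)CCC[C@]2(C)C(=O)OC | intermediate
17 | methyl but-2-ynoate | CC#CC(=O)OC | starting material
18 | methyl (1S,4aR,8aS)-5-[2-(9-borabicyclo[3.3.1]nonan-9-yl)ethyl]-1,4a,6-trimethyl-1,2,3,4,4a,7,8,8a-octahydronaphthalene-1-carboxylate | C(CC1=C(C)CC[C@H]2[C@@]1(C)CCC[C@]2(C)C(=O)OC)B1C2CCCC1CCC2 | intermediate (not isolated)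
19 | methyl (1S,4aR,8aS)-5-[(3E)-5-methoxy-3-methyl-5-oxopent-3-en-1-yl]-1,4a,6-trimethyl-1,2,3,4,4a,7,8,8a-octahydronaphthalene-1-carboxylate | COC(=O)/C=C(C)/CCC1=C(C)CC[C@H]2[C@@]1(C)CCC[C@]2(C)C(=O)OC | intermediate
20 | O-methyl 18,10β-lactonium (dialkoxycarbenium) triflate of methyl ent-halim-13E-en-15-oate (4S,5R,8R,9S,10R) | COC(=O)/C=C(C)/CC[C@]1(C)[C@]23CCC[C@](C)(C(=[O+]C)O2)[C@H]3CC[C@H]1C.[O-]S(=O)(=O)C(F)(F)F | intermediate (not isolated)
21 | methyl (1S,5S,6R,8aS)-5-[(3E)-5-methoxy-3-methyl-5-oxopent-3-en-1-yl]-1,5,6-trimethyl-1,2,3,5,6,7,8,8a-octahydronaphthalene-1-carboxylate | COC(=O)/C=C(C)/CC[C@]1(C)C2=CCC[C@](C)(C(=O)OC)[C@H]2CC[C@H]1C | intermediate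
22 | methyl (1S,5S,6R,8aS)-5-[(3E)-5-hydroxy-3-methylpent-3-en-1-yl]-1,5,6-trimethyl-1,2,3,5,6,7,8,8a-octahydronaphthalene-1-carboxylate | OC/C=C(C)/CC[C@]1(C)C2=CCC[C@](C)(C(=O)OC)[C@H]2CC[C@H]1C | intermediate
23 | methyl (1S,5S,6R,8aS)-5-{2-[(2R,3R)-3-(hydroxymethyl)-2-methyloxiran-2-yl]ethyl}-1,5,6-trimethyl-1,2,3,5,6,7,8,8a-octahydronaphthalene-1-carboxylate | OC[C@H]1O[C@]1(C)CC[C@]1(C)C2=CCC[C@](C)(C(=O)OC)[C@H]2CC[C@H]1C | intermediate
24 | potassium (13R)-alkoxide of the Payne-rearranged (14S)-14,15-epoxide of 23 | [K+].[O-][C@](C)(CC[C@]1(C)C2=CCC[C@](C)(C(=O)OC)[C@H]2CC[C@H]1C)[C@@H]1CO1 | intermediate (not isolated)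
25 | methyl (1S,5S,6R,8aS)-5-[(3R,4S)-3,4,5-trihydroxy-3-methylpentyl]-1,5,6-trimethyl-1,2,3,5,6,7,8,8a-octahydronaphthalene-1-carboxylate | OC[C@H](O)[C@](C)(O)CC[C@]1(C)C2=CCC[C@](C)(C(=O)OC)[C@H]2CC[C@H]1C | intermediate (not isolated)
26 | (1S,5S,6R,8aS)-5-[(3R,4S)-3,4,5-trihydroxy-3-methylpentyl]-1,5,6-trimethyl-1,2,3,5,6,7,8,8a-octahydronaphthalene-1-carboxylic acid | OC[C@H](O)[C@](C)(O)CC[C@]1(C)C2=CCC[C@](C)(C(=O)O)[C@H]2CC[C@H]1C | intermediate
27 | (1S,5S,6R,8aS)-5-[(3R,4S)-4,5-diacetoxy-3-hydroxy-3-methylpentyl]-1,5,6-trimethyl-1,2,3,5,6,7,8,8a-octahydronaphthalene-1-carboxylic acid | CC(=O)OC[C@H](OC(C)=O)[C@](C)(O)CC[C@]1(C)C2=CCC[C@](C)(C(=O)O)[C@H]2CC[C@H]1C | target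

## Step count and risks

Total step count: 12. Longest linear sequence: 12 (fully linear).

Three steps most likely to fail:

Step 8 (the proposed new step). Risks are erosion of the β‑face protonation at C8, O‑demethylation of the dioxolenium ion to the lactone, and equilibration to the 5(10)‑alkene. Fallback with known chemistry, from 19 back to 21: the same acid treatment of 19 is quenched with water, which hydrolyses the ion to the lactone methyl (E)-5-[(4S,5R,8R,9S,10R)-18,10-olido-ent-halimanyl]-3-methylpent-2-enoate F7 (acid‑induced 1,2‑methyl shift and ester capture of a cation are both established). KOH in aqueous MeOH opens the lactone and saponifies the side‑chain ester, and alkylation of the dicarboxylate salt with MeI/K2CO3 in DMF, without acidification, gives the 10β-hydroxy diester dimethyl (4S,5R,8R,9S,10R)-10-hydroxy-ent-halim-13E-ene-15,18-dioate F8. POCl3 in pyridine at 0 °C then effects the classical anti dehydration, for which only H1α is antiperiplanar, returning to 21.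

Step 2. Risks are the enantioselectivity on an α‑substituted enone and C‑alkylation of a hindered enolate beside an ester. Fallback, from 4 and 5 back to 8: copper‑catalysed asymmetric conjugate addition of isopropenylmagnesium bromide to 4 (CuBr·SMe2, chiral ferrocenyl diphosphine, −78 °C) and trapping of the magnesium enolate with 5 in THF/DMPU give (2R,3R)-2-(3-chloropropyl)-2-methyl-3-(prop-1-en-2-yl)cyclohexan-1-one F1. Hydroboration–oxidation (9‑BBN, then NaBO3) gives (2R,3R)-2-(3-chloropropyl)-3-(1-hydroxypropan-2-yl)-2-methylcyclohexan-1-one F2. Jones oxidation, which also returns any over‑reduced ketone, gives 2-[(1R,2R)-2-(3-chloropropyl)-2-methyl-3-oxocyclohexyl]propanoic acid F3, and TMSCHN2/MeOH gives 8.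

Step 7. Risks are the copper step on a neopentylic alkylborane and loss of E selectivity. Fallback, from 14 back to 19 (bypassing 16): but‑3‑yn‑1‑ol undergoes zirconium‑catalysed carboalumination (Me3Al, Cp2ZrCl2) and trapping with ClCO2Me to give methyl (E)-5-hydroxy-3-methylpent-2-enoate F4. I2/PPh3/imidazole gives methyl (E)-5-iodo-3-methylpent-2-enoate F5, and zinc dust/LiCl in THF gives [(3E)-5-methoxy-3-methyl-5-oxopent-3-en-1-yl]zinc iodide F6. Negishi coupling of F6 with triflate 14 (Pd(OAc)2/SPhos, THF/NMP, 60 °C) gives 19.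

Further compounds
F1 | step 2 | (2R,3R)-2-(3-chloropropyl)-2-methyl-3-(prop-1-en-2-yl)cyclohexan-1-one | O=C1CCC[C@H](C(C)=C)[C@@]1(C)CCCCl
F2 | step 2 | (2R,3R)-2-(3-chloropropyl)-3-(1-hydroxypropan-2-yl)-2-methylcyclohexan-1-one | O=C1CCC[C@H](C(C)CO)[C@@]1(C)CCCCl
F3 | step 2 | 2-[(1R,2R)-2-(3-chloropropyl)-2-methyl-3-oxocyclohexyl]propanoic acid | O=C1CCC[C@H](C(C)C(=O)O)[C@@]1(C)CCCCl
F4 | step 7 | methyl (E)-5-hydroxy-3-methylpent-2-enoate | COC(=O)/C=C(C)/CCO
F5 | step 7 | methyl (E)-5-iodo-3-methylpent-2-enoate | COC(=O)/C=C(C)/CCI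
F6 | step 7 | [(3E)-5-methoxy-3-methyl-5-oxopent-3-en-1-yl]zinc iodide | COC(=O)/C=C(C)/CC[Zn]I
F7 | step 8 | methyl (E)-5-[(4S,5R,8R,9S,10R)-18,10-olido-ent-halimanyl]-3-methylpent-2-enoate (18,10β-lactone) | COC(=O)/C=C(C)/CC[C@]1(C)[C@]23CCC[C@](C)(C(=O)O2)[C@H]3CC[C@H]1C
F8 | step 8 | dimethyl (4S,5R,8R,9S,10R)-10-hydroxy-ent-halim-13E-ene-15,18-dioate | COC(=O)/C=C(C)/CC[C@]1(C)[C@@]2(O)CCC[C@](C)(C(=O)OC)[C@H]2CC[C@H]1C
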